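1. At early times birch lost its starting material faster than later: its loss constant (an observed first-order rate constant), minus the natural logarithm of the fraction left per unit time, read 0.429 h⁻¹ over its first reading, but 0.209 h⁻¹ over its last interval.

| flask | starting material | protic impurity | temperature | remark | time |
|---|---|---|---|---|---|
| maple | 0.013 M | 0.44 mM | 5 °C | run made earlier |  |
| birch | 0.013 M | 0.98 mM | 27 °C | run made earlier |  |
| larch | 0.0065 M | 0.65 mM | 5 °C | run made earlier |  |
| west | 0.013 M | 0.650 mM | 15 °C |  | 4.0 h |
| south | 0.013 M | 0.650 mM |  | at 35 °C until 80 min, from then on at −5 °C | 4.0 h |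
| east | 0.013 M | 0.650 mM | 35 °C |  | 4.0 h |
| north-east | 0.013 M | 0.650 mM | −5 °C |  | 4.0 h |

maple run (percent of the starting material charged)

| time / h | target / % | starting material / % |
|---|---|---|
| 0.250 | 0.5 | 99.3 |
| 0.833 | 1.1 | 98.8 |
| 1.33 | 0.8 | 97.7 |
| 2.00 | 1.7 | 96.4 |
| 3.00 | 2.1 | 95.4 |
| 4.00 | 2.1 | 94.3 |

birch run (percent of the starting material charged)

| time / min | target / % | starting material / % |
|---|---|---|
| 6.00 | 2.4 | 95.8 |
| 12.0 | 4.0 | 92.6 |
| 15.0 | 4.3 | 91.0 |
| 30.0 | 6.6 | 85.6 |
| 40.0 | 9.8 | 82.3 |
| 80.0 | 16.3 | 71.6 |

larch run (percent of the starting material charged)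

| time / h | target / % | starting material / % |
|---|---|---|
| 0.333 | 0.3 | 98.7 |
| 0.500 | 0.4 | 98.7 |
| 1.00 | 0.6 | 97.4 |
| 2.00 | 1.4 | 94.9 |
| 4.00 | 2.8 | 90.5 |

(standard deviation of a reading: 0.5 percentage points)

- in a conversion other conformer counts as not yet reacted

- the flask with the highest amount of target, in percent of the starting material charged ("all alike" if they lie within 1.5 percentage points) (west / south / east / north-east / all alike)
- final target, as a percentage of the starting material charged, in west
- final target, as a percentage of the starting material charged, in south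
- final target, as a percentage of the starting material charged, in east
- final target, as a percentage of the starting material charged, in north-east

2. I read that early excess as protic impurity being spent once, taking its share of the charge, because larch, at maple's temperature, held impurity at 10.0% of the charge against 3.38% and lost more, 9.50% against 5.70%.

3. So I carried the late loss constant: maple's last two intervals gave 0.0110 h⁻¹, and a straight line of its logarithm against temperature through maple and birch gave, for 35 °C, the loss constant 0.609 h⁻¹.

4. East's neighbour is birch, but birch stopped after 0.334 time constants, with 71.6% left, while east was due to run 2.44. With impurity's 5.00% taken off, I expected 8.31% left in east.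

5. Birch's target share of the loss, 57.4%, then gave me 52.6% in east, 33.2% in south from its hot period, and 11.3% in west. I trusted the share least, because birch's unaccounted 12.1% exceeded its impurity share.

6. The forecast named east, with 9.3% in west, 24.8% in south, 55% in east and 0.8% in north-east, and held that “the reaction is catalytic and first order in starting material”, where I spent the impurity once.

7. The flasks gave 11.1% in west, 32.3% in south, 39.5% in east and 0.618% in north-east, so east held the most.

    target ⇌ isomer of the product B (K = 0.150, k = 1.10 × 10⁻⁵ s⁻¹, Ea = 94.0 kJ mol⁻¹, ΔH = −51.0 kJ mol⁻¹)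
    starting material ⇌ other conformer (K = 4.40, k = 5.50 × 10⁻⁶ s⁻¹, Ea = 111 kJ mol⁻¹, ΔH = −44.0 kJ mol⁻¹)
    starting material → target (k = 1.40 × 10⁻⁴ s⁻¹, Ea = 99.0 kJ mol⁻¹)
    starting material + protic impurity → quenched substrate (k = 0.120 M⁻¹ s⁻¹, Ea = 61.0 kJ mol⁻¹)
    target ⇌ isomer of the product A (K = 1.30, k = 1.70 × 10⁻⁴ s⁻¹, Ea = 90.0 kJ mol⁻¹, ΔH = −18.0 kJ mol⁻¹)
    other conformer → isomer of the product A (k = 0.00240 s⁻¹, Ea = 85.0 kJ mol⁻¹)
    (constants at 35 °C)

East kept 12% of its starting material, a loss constant of 0.525 h⁻¹ against my 0.609 h⁻¹, and its neighbour read at 1.5 h, with 43.0% left, gives 0.528 h⁻¹. In east the relaxation half-life of target and isomer of the product A by that step alone was 0.640 h, shorter than the 4.0 h run, while the half-life of target by the forward step to isomer of the product B was 18 h, longer than the run. At the end of east, target stood at 39.5% beside 40.5% of isomer of the product A.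

All runs are calculated on assumed constants; the scatter is artificial.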